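If each substrate takes two reagent on its way to double product, you can follow a flask with one balance.

common to all: reagent 1.74 M
- violet: substrate 0.87 M; the very flask that is asked about, followed so far
- blue: substrate 1.7 M; run made earlier
- flask: substrate 0.87 M; time 1.5 h

| run | time / min | double product / % | substrate / % |
|---|---|---|---|
| violet | 4.00 | 67.4 | 12.8 |
| violet | 6.00 | 76.4 | 8.0 |
| violet | 10.0 | 81.8 | 5.1 |
| violet | 15.0 | 84.1 | 2.5 |
| violet | 25.0 | 83.4 | 1.8 |
| violet | 40.0 | 78.1 | 0.9 |
| blue | 4.00 | 32.7 | 33.5 |
| blue | 8.00 | 33.3 | 33.0 |
| blue | 15.0 | 32.7 | 32.8 |
| blue | 25.0 | 30.6 | 32.9 |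
| blue | 50.0 | 26.1 | 33.7 |
| blue | 90.0 | 21.4 | 32.2 |

(scatter of a reading: 0.5 percentage points)



1. time up to 1.5 h at which double product stands highest
2. the amount of double product, in percent of the substrate charged, at that time
3. the first time at which double product reaches 25 %, in the same percent, in min

1. **Demand.** The violet flask stands at 100 % reagent demand, the reagent that full conversion to double product takes, as a fraction of the reagent charge. Reagent used is demand times the sum of double product and half of the mono adduct, counting anything made from double product as double product.

2. **Test on blue.** Its demand is 195 %, so reagent is the limiting reagent there. At 4.00 min, taking the unread remainder as mono adduct, the balance has 96.9 % of the reagent used. In blue, substrate then reads between 32.2 % and 33.7 % up to 90.0 min.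

3. **First instants, violet.** Reagent and substrate are both at full charge, and double product already reads 67.4 % at 4.00 min, so 25 % comes well before that reading. Taking the unread remainder as mono adduct, the balance leaves 22.7 % of the violet reagent at 4.00 min.

4. **Middle.** At 15.0 min, violet substrate reads 2.5 % and double product 84.1 %. With demand at 100 %, the violet charge holds no reagent beyond what full conversion to double product takes.

5. **End.** In blue, double product falls from 33.3 % to 21.4 % while substrate stays flat, which reads as a loss of 0.00539 min⁻¹. My own reckoning puts the violet peak between 15.0 min and 25.0 min, near 84.1 %.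

The forecast gives 0.31 h, 84.6 % and 1.05 min, on the ground that “Its peak comes where the remaining formation drops to the decay rate”.

The flask gives 0.289 h, 84.5 % and 0.969 min.

    reagent + mono adduct → double product (k = 0.0140 M⁻¹ s⁻¹)
    double product → over-reaction product (k = 9.40 × 10⁻⁵ s⁻¹)
    substrate + reagent → mono adduct (k = 0.0110 M⁻¹ s⁻¹)

In the first minutes the two additions ran: by 0.150 h the violet flask held 5.24 % substrate, 10.6 % mono adduct and 81.1 % double product. Double product went on turning into over-reaction product, 7.01 % at 0.289 h and 37.2 % at 1.50 h. At 0.289 h the balance leaves 5.51 % of the reagent, and the flask holds 5.51 %. A neighbour flask, charged with 0.52 M substrate, has a demand of 59.8 %; it ends with 0 % substrate and 0 % mono adduct, so the balance leaves 40.2 %, and it holds 40 % of its reagent.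

All runs stem from a simulated flask for an exercise.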